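**Plan**

- Retrosynthesis: both aryl–C7' bonds are cut in one retro double Friedel–Crafts step. These are guaiacyl C1'–C7', which joins the two halves, and ring carbon C2–C7', which closes the carbocycle. This leads to guaiacol and an open-chain (2R,3R)-4-aryl-2,3-dimethylbutanal. The aryl–C7 bond is then cut, at the aryl ketone level, to an arylzinc and meso-2,3-dimethylsuccinic anhydride.
- Enabling feature: C7' is a diarylmethine carbon bonded to the most nucleophilic carbon of each ring (guaiacyl C1' para to 4'-OH; ring carbon C2 ortho and para to the 3- and 5-OMe groups), so it can arrive as an aldehyde carbon. In the open chain the 4-hydroxy-3,5-dimethoxyphenyl ring has equivalent C2 and C6, so ring closure has one outcome. The C7–C8(Me)–C8'(Me)–C7' unit with cis methyls is a meso-succinic unit.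
- Forward: a desymmetrising arylation of the anhydride makes the aryl–C7 bond; hydrogenolysis and esterification follow, then reduction to the aldehyde. The key step closes the carbocycle (the only ring made) and then forms the guaiacyl–C7' bond in the same flask.
- Stereochemistry: the cis C8/C8' relationship comes from the meso anhydride and the absolute configuration from the chiral Rh catalyst. C7' is set by substrate control, with guaiacol adding to the planar benzylic cation anti to both methyl groups.

Key step: step 6

Remark: in step 3 the antipode of the TADDOL-derived phosphoramidite that delivers the (2R,3S) acid is used; both antipodes are available from the two tartaric acids, and compounds 1, 3 and 11 are taken as commercial.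

**Step 1**
Reactants: 1 4-bromo-2,6-dimethoxyphenol
Product: 2 2-(benzyloxy)-5-bromo-1,3-dimethoxybenzene
Conditions: BnBr, K2CO3, DMF, rt
Reagents that add atoms: benzyl bromide, BrCc1ccccc1
Why: Williamson ether synthesis on the phenoxide should mask the acidic OH before the halogen–metal exchange of step 3.

**Step 2**
Reactants: 3 meso-2,3-dimethylsuccinic acid
Product: 4 cis-2,3-dimethylsuccinic anhydride, (3R,4S)-3,4-dimethyloxolane-2,5-dione
Conditions: AcCl, reflux; evaporate
Reagents that add atoms: none
Why: Cyclodehydration of a 1,4-diacid touches no bond at either stereocentre, so the meso acid should give the cis anhydride with the two methyl groups on one face.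

**Step 3**
Reactants: 2 2-(benzyloxy)-5-bromo-1,3-dimethoxybenzene, 4 cis-2,3-dimethylsuccinic anhydride
Product: 7 (2R,3S)-4-[4-(benzyloxy)-3,5-dimethoxyphenyl]-2,3-dimethyl-4-oxobutanoic acid, via aryllithium 5 (not isolated), via arylzinc triflate 6 (not isolated)
Conditions: 2, n-BuLi, THF, −78 °C; Zn(OTf)2, −78 °C → rt; then 4, [Rh(cod)Cl]2 (cat.), TADDOL-derived phosphoramidite (cat.), THF, 50 °C; 1 M HCl work-up; recrystallise
Reagents that add atoms: none
Why: Li–Br exchange and transmetallation give arylzinc 6, and the Rh(I)/phosphoramidite catalyst inserts into one of the two enantiotopic acyl–oxygen bonds of 4 and transfers the aryl group (enantioselective desymmetrising cross-coupling of a meso anhydride with an organozinc), so the ligand sets the absolute configuration while the cis-methyl relationship is carried over untouched.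

**Step 4**
Reactants: 7 (2R,3S)-4-[4-(benzyloxy)-3,5-dimethoxyphenyl]-2,3-dimethyl-4-oxobutanoic acid
Product: 9 methyl (2R,3R)-4-(4-hydroxy-3,5-dimethoxyphenyl)-2,3-dimethylbutanoate, via phenol acid 8 (not isolated)
Conditions: H2 (4 atm), 10% Pd/C, MeOH, HCl (cat.), rt; filter; then reflux in the same HCl/MeOH
Reagents that add atoms: methanol, CO
Why: Pd-catalysed hydrogenolysis should remove the benzyl ether and reduce the electron-rich aryl ketone through the benzylic alcohol to CH2, after which Fischer esterification in the same acidic methanol gives the ester; no bond at a stereocentre is made or broken, and the C3 descriptor changes from S to R only through the CIP priorities.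

**Step 5**
Reactants: 9 methyl (2R,3R)-4-(4-hydroxy-3,5-dimethoxyphenyl)-2,3-dimethylbutanoate
Product: 10 (2R,3R)-4-(4-hydroxy-3,5-dimethoxyphenyl)-2,3-dimethylbutanal
Conditions: DIBAL-H (2.2 equiv), CH2Cl2, −78 °C; MeOH, then aq. Rochelle salt; crude aldehyde used at once
Reagents that add atoms: none
Why: In this DIBAL-H partial reduction of an ester the first equivalent is consumed by the phenol and the second adds once to the ester, and the tetrahedral aluminium hemiacetal should persist at −78 °C until the quench, so the aldehyde is released only on work-up and its α-stereocentre is left alone.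

**Step 6**
Reactants: 10 (2R,3R)-4-(4-hydroxy-3,5-dimethoxyphenyl)-2,3-dimethylbutanal, 11 guaiacol (2-methoxyphenol)
Product: 13 (−)-(7'R,8R,8'R)-4,4'-dihydroxy-3,3',5-trimethoxy-2,7'-cyclolignan, via tetralol 12 (not isolated)
Conditions: 11 (4 equiv), BF3·OEt2 (0.5 equiv), CH2Cl2, −40 → 0 °C, slow addition of 10; aq. NaHCO3
Reagents that add atoms: none
Why: BF3 activates the aldehyde of 10, and the tethered ring attacks it through C2, the carbon ortho and para to its two methoxy groups, in a 6-exo-trig Friedel–Crafts hydroxyalkylation that closes the carbocycle to tetralol 12; the two ortho carbons of the 4-hydroxy-3,5-dimethoxyphenyl ring are equivalent, so only one ring-closure product is possible. Ionisation of 12 gives a benzylic cation at C7' that is stabilised by the ortho and para methoxy groups of the new tetralin ring, and guaiacol 11 attacks it through the carbon para to its hydroxyl group, which forms the aryl–C7' bond. The closest known reaction type is the acid-mediated double arylation of an aldehyde by two arenes (Baeyer-type hydroxyalkylation followed by Friedel–Crafts alkylation) in its cyclising form, together with the BF3-promoted C-arylation of cyclic benzylic alcohols by phenols. The new stereocentre C7' is controlled by the cis methyl groups at C8 and C8': in the half-chair cation the C8' methyl is pseudoaxial and both methyls lie on one face, so axial attack from the other face should give the 7',8'-trans, 7',8-trans (7'R) product, which places the aryl group pseudoaxial and away from the peri methoxy group. The step needs site selectivity on guaiacol, which the stronger para-directing hydroxyl (hydrogen-bonded to the methoxy oxygen) should provide, and it needs capture of the cation to outrun loss of the C8' proton, which the excess of guaiacol and the low temperature serve. The carbinol centre of 12 is transient and is erased on ionisation, so it needs no control.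

**Compound list**

1 | 4-bromo-2,6-dimethoxyphenol | COc1cc(Br)cc(OC)c1O | starting material
2 | 2-(benzyloxy)-5-bromo-1,3-dimethoxybenzene | COc1cc(Br)cc(OC)c1OCc1ccccc1 | intermediate
3 | meso-2,3-dimethylsuccinic acid, (2R,3S)-2,3-dimethylbutanedioic acid | OC(=O)[C@H](C)[C@H](C)C(=O)O | starting material
4 | cis-2,3-dimethylsuccinic anhydride, (3R,4S)-3,4-dimethyloxolane-2,5-dione | O=C1[C@H](C)[C@H](C)C(=O)O1 | intermediate
5 | [4-(benzyloxy)-3,5-dimethoxyphenyl]lithium | COc1cc([Li])cc(OC)c1OCc1ccccc1 | intermediate (not isolated)
6 | [4-(benzyloxy)-3,5-dimethoxyphenyl]zinc trifluoromethanesulfonate | COc1cc([Zn]OS(=O)(=O)C(F)(F)F)cc(OC)c1OCc1ccccc1 | intermediate (not isolated)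
7 | (2R,3S)-4-[4-(benzyloxy)-3,5-dimethoxyphenyl]-2,3-dimethyl-4-oxobutanoic acid | OC(=O)[C@H](C)[C@H](C)C(=O)c1cc(OC)c(OCc2ccccc2)c(OC)c1 | intermediate
8 | (2R,3R)-4-(4-hydroxy-3,5-dimethoxyphenyl)-2,3-dimethylbutanoic acid | OC(=O)[C@H](C)[C@H](C)Cc1cc(OC)c(O)c(OC)c1 | intermediate (not isolated)
9 | methyl (2R,3R)-4-(4-hydroxy-3,5-dimethoxyphenyl)-2,3-dimethylbutanoate | COC(=O)[C@H](C)[C@H](C)Cc1cc(OC)c(O)c(OC)c1 | intermediate
10 | (2R,3R)-4-(4-hydroxy-3,5-dimethoxyphenyl)-2,3-dimethylbutanal | O=C[C@H](C)[C@H](C)Cc1cc(OC)c(O)c(OC)c1 | intermediate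
11 | guaiacol, 2-methoxyphenol | COc1ccccc1O | starting material
12 | (2R,3R)-6,8-dimethoxy-2,3-dimethyl-1,2,3,4-tetrahydronaphthalene-1,7-diol (C1 epimers) | OC1c2c(cc(OC)c(O)c2OC)C[C@@H](C)[C@H]1C | intermediate (not isolated)
13 | (−)-(7'R,8R,8'R)-4,4'-dihydroxy-3,3',5-trimethoxy-2,7'-cyclolignan, (6R,7R,8R)-8-(4-hydroxy-3-methoxyphenyl)-1,3-dimethoxy-6,7-dimethyl-5,6,7,8-tetrahydronaphthalen-2-ol | COc1cc([C@@H]2c3c(cc(OC)c(O)c3OC)C[C@@H](C)[C@H]2C)ccc1O | target

Total step count: 6. Longest linear sequence: 5 steps (steps 1, 3, 4, 5, 6 from 1, or steps 2, 3, 4, 5, 6 from 3).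

**Steps most likely to fail**

Step 6. Three processes may go wrong. Guaiacol may attack through the carbon para to its methoxy group instead of para to its hydroxyl. The benzylic cation may lose the C8' proton and be re-protonated, which would erode the cis-dimethyl relationship. The product may undergo further Friedel–Crafts alkylation to oligomers. The fallback sets out from 10 and fixes the site of the aryl bond with a carbon–metal bond. The Grignard reagent [4-(benzyloxy)-3-methoxyphenyl]magnesium bromide F1 is made from commercial 1-(benzyloxy)-4-bromo-2-methoxybenzene and Mg in THF. It is added in excess to 10 at −78 °C, the first equivalent being consumed by the phenol, to give the diaryl carbinol (2R,3R)-1-[4-(benzyloxy)-3-methoxyphenyl]-4-(4-hydroxy-3,5-dimethoxyphenyl)-2,3-dimethylbutan-1-ol F2 as a mixture of carbinol epimers. TFA in CH2Cl2 at 0 °C should ionise this para-alkoxybenzylic alcohol, and the cation should close onto ring carbon C2 (Friedel–Crafts cyclialkylation through a chair-like transition state with the aryl group trans to the C8' methyl). This gives the benzyl ether (6R,7R,8R)-8-[4-(benzyloxy)-3-methoxyphenyl]-1,3-dimethoxy-6,7-dimethyl-5,6,7,8-tetrahydronaphthalen-2-ol F3. Hydrogenolysis (H2, Pd/C, EtOAc) then comes back to the route at 13.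

Step 3. The catalyst may discriminate poorly between the two enantiotopic acyl–oxygen bonds, or transmetallation of the electron-rich arylzinc may be slow; the result would be low enantiomeric purity or low conversion. The fallback sets out from 4 and separates desymmetrisation from C–C bond formation. Alkaloid-catalysed methanolysis (MeOH, Et2O, −20 °C) should give the half-ester (2S,3R)-4-methoxy-2,3-dimethyl-4-oxobutanoic acid F4; the catalyst is (DHQD)2AQN or its pseudoenantiomer (DHQ)2AQN, whichever gives the (2S,3R) half-ester. Thioesterification (EtSH, DCC, cat. DMAP, CH2Cl2, 0 °C) gives methyl (2R,3S)-4-(ethylsulfanyl)-2,3-dimethyl-4-oxobutanoate F5. Fukuyama coupling with arylzinc 6 (cat. PdCl2(PPh3)2, THF/toluene, rt) gives the keto ester methyl (2R,3S)-4-[4-(benzyloxy)-3,5-dimethoxyphenyl]-2,3-dimethyl-4-oxobutanoate F6. Hydrogenation under the first-stage conditions of step 4 comes back to the route at 9.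

Step 5. The aluminium hemiacetal may collapse early, leading to over-reduction to the primary alcohol, or the aldehyde may epimerise at C2 during work-up. The fallback sets out from 9 and relies on a stable chelate instead of kinetic control. Amidation with MeNHOMe·HCl and excess i-PrMgCl (THF, −20 °C) should give the Weinreb amide (2R,3R)-4-(4-hydroxy-3,5-dimethoxyphenyl)-N-methoxy-N,2,3-trimethylbutanamide F7. LiAlH4 (THF, −40 → 0 °C) reduces it to a chelated hemiaminal that releases the aldehyde only on cold acidic work-up, which comes back to the route at 10.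

**Further compounds**

F1 | step 6 | [4-(benzyloxy)-3-methoxyphenyl]magnesium bromide | COc1cc([Mg]Br)ccc1OCc1ccccc1
F2 | step 6 | (2R,3R)-1-[4-(benzyloxy)-3-methoxyphenyl]-4-(4-hydroxy-3,5-dimethoxyphenyl)-2,3-dimethylbutan-1-ol (C1 epimers) | COc1cc(C(O)[C@H](C)[C@H](C)Cc2cc(OC)c(O)c(OC)c2)ccc1OCc1ccccc1
F3 | step 6 | (6R,7R,8R)-8-[4-(benzyloxy)-3-methoxyphenyl]-1,3-dimethoxy-6,7-dimethyl-5,6,7,8-tetrahydronaphthalen-2-ol | COc1cc([C@@H]2c3c(cc(OC)c(O)c3OC)C[C@@H](C)[C@H]2C)ccc1OCc1ccccc1
F4 | step 3 | (2S,3R)-4-methoxy-2,3-dimethyl-4-oxobutanoic acid | COC(=O)[C@H](C)[C@H](C)C(=O)O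
F5 | step 3 | methyl (2R,3S)-4-(ethylsulfanyl)-2,3-dimethyl-4-oxobutanoate | COC(=O)[C@H](C)[C@H](C)C(=O)SCC
F6 | step 3 | methyl (2R,3S)-4-[4-(benzyloxy)-3,5-dimethoxyphenyl]-2,3-dimethyl-4-oxobutanoate | COC(=O)[C@H](C)[C@H](C)C(=O)c1cc(OC)c(OCc2ccccc2)c(OC)c1
F7 | step 5 | (2R,3R)-4-(4-hydroxy-3,5-dimethoxyphenyl)-N-methoxy-N,2,3-trimethylbutanamide | CON(C)C(=O)[C@H](C)[C@H](C)Cc1cc(OC)c(O)c(OC)c1
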